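**Retrosynthetic overview**

1. Ring A is bought as an arene: (S)-2-methylbutanoic acid 1 acylates phloroglucinol 2 (through acid chloride 3) to give ketone 4, and dearomative gem-dimethylation gives triketone 5.
2. Rings C and D (nine- and four-membered, C1 and C9 already set) are bought as (−)-β-caryophyllene 6.
3. Key disconnection: the dihydropyran ring B is opened by a retro-oxa-Diels–Alder reaction to the o-quinone methide 7 and the trans C4=C5 bond of 6.
4. 7 is not reached by the usual oxidation of a ring methyl group but is cut again at its exocyclic C=CH2 to 5 + formaldehyde. One domino Knoevenagel/oxa-Diels–Alder step then forms three bonds, ring B and both new stereocentres of target 8.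
5. Ring order: A (purchased, dearomatised in step 2) and C/D (purchased) first, ring B last.

Assumption: the hydroxy-enone in the target SMILES is one tautomer of an enolised β-triketone and all tautomers are treated as the same compound; commercial (−)-β-caryophyllene (1R,9S,4E) and (S)-2-methylbutanoic acid (≥98% ee) are used.

**Route**

Step 1
Reactants: 1 (2S)-2-methylbutanoic acid; 2 phloroglucinol (benzene-1,3,5-triol, anhydrous)
Product: 4 (2S)-2-methyl-1-(2,4,6-trihydroxyphenyl)butan-1-one, via (2S)-2-methylbutanoyl chloride 3 (not isolated)
Conditions: (COCl)2 (1.1 equiv), DMF (cat.), CH2Cl2, 0 °C → rt, 2 h; then added to 2 (1.2 equiv), AlCl3 (3.5 equiv), CH2Cl2/PhNO2 1:1, 0 °C → rt, 16 h; 1 M HCl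
Reagents that add atoms: none
Why: Friedel–Crafts C-acylation with the acid chloride made in the same flask without base (no ketene, so the α-centre is not touched); the chelated aryl ketone deactivates the ring against a second acylation, all three ring positions are equivalent, and the (S) centre of 1 is carried through (ee of 4 checked by chiral HPLC).

Step 2
Reactants: 4 (2S)-2-methyl-1-(2,4,6-trihydroxyphenyl)butan-1-one
Product: 5 3,5-dihydroxy-6,6-dimethyl-2-[(2S)-2-methylbutanoyl]cyclohexa-2,4-dien-1-one (dienol form of the 2-acyl-4,4-dimethylcyclohexane-1,3,5-trione)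
Conditions: NaOMe (3.0 equiv), MeI (2.2 equiv, slow addition), MeOH, 0 °C → rt, 8 h; 1 M HCl
Reagents that add atoms: iodomethane, CI
Why: Alkylative dearomatisation (double C-methylation of the phloroglucinol polyanion): the second methyl enters preferentially at the already methylated, most electron-rich ring carbon, and the resulting gem-dimethyl triketonate is much less nucleophilic, so 2.2 equiv of MeI stops mainly at 5; no stereocentre is formed, and the side-chain centre is safe because its carbonyl is part of the delocalised triketonate and resists α-deprotonation.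

Step 3
Reactants: 5 3,5-dihydroxy-6,6-dimethyl-2-[(2S)-2-methylbutanoyl]cyclohexa-2,4-dien-1-one; 6 (−)-β-caryophyllene [(1R,4E,9S)-4,11,11-trimethyl-8-methylidenebicyclo[7.2.0]undec-4-ene]
Product: 8 the target (6/6/9/4 tetracycle; caryophyllane numbering 1R,4S,5R,9S; side chain 2S), via o-quinone methide 7 (not isolated)
Conditions: (CH2O)n (2.0 equiv), 6 (3.0 equiv), ethylenediammonium diacetate (10 mol %), 1,4-dioxane, 80 °C, sealed tube, 5 added over 4 h, then 8 h; SiO2 chromatography, then preparative HPLC
Reagents that add atoms: formaldehyde (used as paraformaldehyde), C=O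
Why: Domino Knoevenagel condensation/inverse-electron-demand oxa-Diels–Alder reaction: 5 condenses with formaldehyde at its only ring C–H to give 7, whose CH2=C–C=O unit on the CMe2 side (the other flanking oxygen is held as the hydrogen-bonded enol of the acyl group) adds suprafacially to the strained trans C4=C5 bond of 6 with O on the more substituted C4 and CH2 on C5, so the E geometry fixes the trans ring fusion, and attack on the outer face of the ββ conformer of 6 (the face opposite to the one epoxidised in natural caryophyllene oxide) gives 4S,5R while C1, C9 and the side-chain centre are untouched; the 4R,5S epimer from the other face is expected to be the larger part (about 2:1) and is separated.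

**Compound list**

1 | (2S)-2-methylbutanoic acid | CC[C@H](C)C(=O)O | starting material
2 | phloroglucinol (benzene-1,3,5-triol) | Oc1cc(O)cc(O)c1 | starting material
3 | (2S)-2-methylbutanoyl chloride | CC[C@H](C)C(=O)Cl | intermediate (not isolated)
4 | (2S)-2-methyl-1-(2,4,6-trihydroxyphenyl)butan-1-one | CC[C@H](C)C(=O)c1c(O)cc(O)cc1O | intermediate
5 | 3,5-dihydroxy-6,6-dimethyl-2-[(2S)-2-methylbutanoyl]cyclohexa-2,4-dien-1-one | CC[C@H](C)C(=O)C1=C(O)C=C(O)C(C)(C)C1=O | intermediate
6 | (−)-β-caryophyllene, (1R,4E,9S)-4,11,11-trimethyl-8-methylidenebicyclo[7.2.0]undec-4-ene | C/C1=C\CCC(=C)[C@H]2CC(C)(C)[C@@H]2CC1 | starting material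
7 | 5-hydroxy-2,2-dimethyl-6-methylidene-4-[(2S)-2-methylbutanoyl]cyclohex-4-ene-1,3-dione (o-quinone methide) | C=C1C(=O)C(C)(C)C(=O)C(C(=O)[C@@H](C)CC)=C1O | intermediate (not isolated)
8 | target: 5-hydroxy-8,8-dimethyl-6-[(2S)-2-methylbutanoyl]-4H-chromen-7(8H)-one (ring A/B) fused through O1–C2 and C3 to C4 and C5 of the (1R,4S,5R,9S)-caryophyllane unit, 8(13)-exocyclic methylene intact | C=C1CC[C@@H]2CC3=C(O[C@@]2(C)CC[C@@H]2[C@@H]1CC2(C)C)C(C)(C)C(=O)C(C(=O)[C@@H](C)CC)=C3O | target

**Summary**

Total step count: 3. Longest linear sequence: 3 (1/2 → 4 → 5 → 8; 6 enters in the last step).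

Expected yields (estimates, not measured): step 1 about 60–70%, step 2 about 50–60%, step 3 about 50–60% of combined adducts, of which 8 is roughly one third (about 15–20% isolated).

**Steps most likely to fail, with fallbacks**

Step 3 (highest risk). Two problems are expected:
- The quinone methide 7 can be intercepted by unreacted 5 to give a methylene-bridged dimer. Slow addition of 5 and excess 6 are meant to suppress this.
- The face of 6 that leads to 8 is the less favoured one, and no reagent control is available.

Fallback: it sets out from 5 and comes back to the route at 7. 5 is C-methylated once more (NaOMe 1.5 equiv, MeI 1.1 equiv, MeOH, 0 °C → rt) to 3,5-dihydroxy-4,6,6-trimethyl-2-[(2S)-2-methylbutanoyl]cyclohexa-2,4-dien-1-one F1. F1 is then dehydrogenated at its ring methyl group with Ag2O (2.0 equiv) and TEMPO (20 mol %, regenerated by Ag2O) in THF at rt in the presence of 6 (3 equiv). This gives the same quinone methide 7 with no formaldehyde and no unblocked nucleophilic triketone in the flask, and 7 adds to 6 as in step 3 to give 8. The face selectivity is unchanged, so the same separation is needed.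

Step 2. Mixtures of mono-, gem-di- and tri-C-methylated products (and some O-methylation) can lower the yield of 5.

Fallback: it sets out from 4 and comes back to the route at 8, with dearomatisation and cycloaddition in the reverse order.
- 4, paraformaldehyde and 6 (NaOAc, AcOH, 80 °C) react through the aromatic o-quinone methide 3,5-dihydroxy-6-methylidene-4-[(2S)-2-methylbutanoyl]cyclohexa-2,4-dien-1-one F2 (not isolated) to give the caryophyllane-fused 5,7-dihydroxy-6-[(2S)-2-methylbutanoyl]chroman F3.
- F3 has its ether oxygen para to the acyl group and the 4S,5R configuration. It must be separated from the regioisomer cyclised through the oxygen next to the acyl group and from the C4/C5 epimer.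
- F3 is then gem-dimethylated at its single unsubstituted ring carbon (NaOMe, MeI, MeOH, 0 °C → rt), which dearomatises ring A and gives 8 directly. The only other C-nucleophilic site is the hindered ring-fusion carbon.

Step 1. Partial racemisation of the α-centre under AlCl3, or over-acylation, is possible.

Fallback: it sets out from 3 and comes back to the route at 4. 3 acylates commercial 1,3,5-trimethoxybenzene (AlCl3 1.1 equiv, CH2Cl2, −20 °C, 30 min) to give (2S)-2-methyl-1-(2,4,6-trimethoxyphenyl)butan-1-one F4. This is a much faster, low-temperature Friedel–Crafts reaction on an arene without free OH groups. The three methyl ethers are then cleaved (BBr3 6 equiv, CH2Cl2, −78 °C → rt) to give 4.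

**Further compounds**

F1 | step 3 | 3,5-dihydroxy-4,6,6-trimethyl-2-[(2S)-2-methylbutanoyl]cyclohexa-2,4-dien-1-one | CC[C@H](C)C(=O)C1=C(O)C(C)=C(O)C(C)(C)C1=O
F2 | step 2 | 3,5-dihydroxy-6-methylidene-4-[(2S)-2-methylbutanoyl]cyclohexa-2,4-dien-1-one (aromatic-series o-quinone methide, not isolated) | C=C1C(=O)C=C(O)C(C(=O)[C@@H](C)CC)=C1O
F3 | step 2 | caryophyllane-fused 5,7-dihydroxy-6-[(2S)-2-methylbutanoyl]chroman (1R,4S,5R,9S) | C=C1CC[C@@H]2Cc3c(O[C@@]2(C)CC[C@@H]2[C@@H]1CC2(C)C)cc(O)c(C(=O)[C@@H](C)CC)c3O
F4 | step 1 | (2S)-2-methyl-1-(2,4,6-trimethoxyphenyl)butan-1-one | CC[C@H](C)C(=O)c1c(OC)cc(OC)cc1OC
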